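**Retrosynthetic overview**

1. Quinone 30 ⇐ phenol 29 (para-oxidation) ⇐ MOM ether 28; the C1'–C2' bond and the 2'E alkene come from methylalumination of terminal alkyne 26 and Pd-catalysed coupling with benzylic chloride 9.
2. 26 ⇐ C8'–C9' bond: lithiated allylic sulfone 16 opens terminal epoxide 22, then hydride desulfonylation and desilylation.
3. 22 ⇐ nerol 17: Sharpless epoxidation, tosylation, acid hydrolysis with inversion at the tertiary carbon, reclosure, silylation (sets 10'R,11'R).
4. 16 ⇐ prenyl bromide 11 + lithiated 1-(trimethylsilyl)propyne 10, E-selective SeO2 oxidation, bromide, sulfinate.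
5. Ring order: the single carbocycle is closed first (Michael addition of 1 to acrolein, then intramolecular aldol condensation to cyclohexenone 5), aromatised to salicylate 6 (its ester carbon becomes C1') and oxidised to the quinone only in the last step.

Assumption: side-chain carbons are called C1'–C16' counted from the ring, and reagents that only deliver a small group (given under "Reagents that add atoms") are not numbered.

**Fragment A (steps 1–6)**

Step 1
Reactants: 1 ethyl 3-oxopentanoate; 2 acrolein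
Product: 3 ethyl 3-oxo-2-(3-oxopropyl)pentanoate (racemic)
Conditions: NaOEt (5 mol %), EtOH, −20 → 0 °C, slow addition of 2 to 1 (1.2 equiv)
Reagents that add atoms: none
Why: Base-catalysed Michael addition of the doubly activated C2 enolate of 1 to acrolein is fast at low temperature, and slow addition of the acceptor favours the monoadduct; the new stereocentre is lost later.

Step 2
Reactants: 3 ethyl 3-oxo-2-(3-oxopropyl)pentanoate
Product: 5 ethyl 3-methyl-2-oxocyclohex-3-ene-1-carboxylate (racemic), via aldol adduct 4 (not isolated)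
Conditions: p-TsOH·H2O (10 mol %), toluene, reflux, Dean–Stark
Reagents that add atoms: none
Why: Intramolecular aldol condensation (the ring-forming half of a Robinson-type annulation): the ethyl-side enol of the ketone is the only nucleophile that reaches the aldehyde through a six-membered transition state, and azeotropic removal of water makes the conjugated enone irreversible.

Step 3
Reactants: 5 ethyl 3-methyl-2-oxocyclohex-3-ene-1-carboxylate
Product: 6 ethyl 2-hydroxy-3-methylbenzoate
Conditions: DDQ (1.2 equiv), 1,4-dioxane, 100 °C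
Reagents that add atoms: none
Why: DDQ dehydrogenation of the enolised cyclohexenone β-keto ester is driven by aromatisation and leaves OH, CH3 and CO2Et on three adjacent ring carbons with no regiochemical choice.

Step 4
Reactants: 6 ethyl 2-hydroxy-3-methylbenzoate
Product: 7 ethyl 2-(methoxymethoxy)-3-methylbenzoate
Conditions: NaH (1.2 equiv), MOMCl (1.3 equiv), DMF, 0 → 20 °C
Reagents that add atoms: chloromethyl methyl ether (MOMCl), COCCl
Why: Williamson-type O-alkylation of the sodium phenoxide gives an acetal that survives the hydride, organoaluminium and palladium steps.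

Step 5
Reactants: 7 ethyl 2-(methoxymethoxy)-3-methylbenzoate
Product: 8 [2-(methoxymethoxy)-3-methylphenyl]methanol
Conditions: LiAlH4 (1.0 equiv), THF, 0 °C; NaOH/H2O work-up
Reagents that add atoms: none
Why: LiAlH4 reduction of the aryl ester to the benzylic alcohol leaves the MOM acetal untouched.

Step 6
Reactants: 8 [2-(methoxymethoxy)-3-methylphenyl]methanol
Product: 9 1-(chloromethyl)-2-(methoxymethoxy)-3-methylbenzene
Conditions: N-chlorosuccinimide (1.2 equiv), PPh3 (1.2 equiv), CH2Cl2, 0 → 20 °C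
Reagents that add atoms: N-chlorosuccinimide, O=C1CCC(=O)N1Cl
Why: Appel-type chlorination through the alkoxyphosphonium salt runs under neutral conditions, so the acid-labile MOM group is kept.

**Fragment B (steps 7–10)**

Step 7
Reactants: 10 trimethyl(prop-1-yn-1-yl)silane; 11 1-bromo-3-methylbut-2-ene (prenyl bromide)
Product: 13 trimethyl(6-methylhept-5-en-1-yn-1-yl)silane, via propargyllithium 12 (not isolated)
Conditions: 10, n-BuLi (1.0 equiv), THF, −78 → −20 °C; then 11, −78 → 20 °C
Reagents that add atoms: none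
Why: Propargylic lithiation of 10 and SN2 alkylation with the primary allylic bromide (Corey-type propargylation) gives the 1,5-enyne, the silyl group blocking the acetylenic position.

Step 8
Reactants: 13 trimethyl(6-methylhept-5-en-1-yn-1-yl)silane
Product: 14 (2E)-2-methyl-7-(trimethylsilyl)hept-2-en-6-yn-1-ol
Conditions: SeO2 (20 mol %), t-BuOOH (3 equiv), salicylic acid (10 mol %), CH2Cl2, 20 °C
Reagents that add atoms: selenium dioxide (oxygen carrier), O=[Se]=O; tert-butyl hydroperoxide, CC(C)(C)OO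
Why: Sharpless SeO2/t-BuOOH allylic oxidation (ene reaction then 2,3-sigmatropic shift) hydroxylates the E-methyl group of the trisubstituted alkene, which sets the 6'E geometry.

Step 9
Reactants: 14 (2E)-2-methyl-7-(trimethylsilyl)hept-2-en-6-yn-1-ol
Product: 15 [(5E)-7-bromo-6-methylhept-5-en-1-yn-1-yl]trimethylsilane
Conditions: CBr4 (1.2 equiv), PPh3 (1.25 equiv), CH2Cl2, 0 °C
Reagents that add atoms: carbon tetrabromide, BrC(Br)(Br)Br
Why: Appel bromination of the primary allylic alcohol is an SN2 process without allylic transposition or loss of alkene geometry.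

Step 10
Reactants: 15 [(5E)-7-bromo-6-methylhept-5-en-1-yn-1-yl]trimethylsilane
Product: 16 trimethyl[(5E)-6-methyl-7-(phenylsulfonyl)hept-5-en-1-yn-1-yl]silane
Conditions: PhSO2Na (1.5 equiv), DMF, 20 °C
Reagents that add atoms: sodium benzenesulfinate, [Na+].[O-]S(=O)c1ccccc1
Why: SN2 S-alkylation of the soft sulfinate gives the allylic sulfone, whose α-CH2 (future C8') is acidic.

**Fragment C (steps 11–15)**

Step 11
Reactants: 17 nerol, (2Z)-3,7-dimethylocta-2,6-dien-1-ol
Product: 18 [(2R,3S)-3-methyl-3-(4-methylpent-3-en-1-yl)oxiran-2-yl]methanol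
Conditions: Ti(OiPr)4 (10 mol %), D-(−)-diethyl tartrate (12 mol %), t-BuOOH (2 equiv), 4 Å molecular sieves, CH2Cl2, −20 °C
Reagents that add atoms: tert-butyl hydroperoxide, CC(C)(C)OO
Why: Sharpless asymmetric epoxidation is specific for the allylic-alcohol alkene, and with D-(−)-diethyl tartrate the Z-alcohol gives the (2R,3S)-epoxide in about 90–94 % ee.

Step 12
Reactants: 18 [(2R,3S)-3-methyl-3-(4-methylpent-3-en-1-yl)oxiran-2-yl]methanol
Product: 19 [(2R,3S)-3-methyl-3-(4-methylpent-3-en-1-yl)oxiran-2-yl]methyl 4-methylbenzenesulfonate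
Conditions: TsCl (1.2 equiv), Et3N (1.5 equiv), DMAP (5 mol %), CH2Cl2, 0 °C
Reagents that add atoms: 4-methylbenzenesulfonyl chloride, Cc1ccc(cc1)S(=O)(=O)Cl
Why: Sulfonylation of the primary alcohol makes C1 (future C9') an electrophile and inductively deactivates the adjacent epoxide carbon for the next step.

Step 13
Reactants: 19 [(2R,3S)-3-methyl-3-(4-methylpent-3-en-1-yl)oxiran-2-yl]methyl 4-methylbenzenesulfonate
Product: 20 (2R,3R)-2,3-dihydroxy-3,7-dimethyloct-6-en-1-yl 4-methylbenzenesulfonate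
Conditions: HClO4 (5 mol %), THF/H2O 3:1, 0 → 20 °C
Reagents that add atoms: water, O
Why: Acid-catalysed epoxide hydrolysis: water attacks the protonated epoxide at the tertiary carbon with inversion (borderline SN2) while the C2–O bond is kept, so the cis-epoxide gives the (2R,3R)-diol, which is the 10'R,11'R array.

Step 14
Reactants: 20 (2R,3R)-2,3-dihydroxy-3,7-dimethyloct-6-en-1-yl 4-methylbenzenesulfonate
Product: 21 (2R)-6-methyl-2-[(2R)-oxiran-2-yl]hept-5-en-2-ol
Conditions: K2CO3 (1.5 equiv), MeOH, 0 °C, 30 min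
Reagents that add atoms: none
Why: Intramolecular Williamson etherification (3-exo-tet) by the secondary alkoxide on the primary tosylate forms the terminal epoxide without touching either stereocentre, and low temperature with short time avoids Payne equilibration.

Step 15
Reactants: 21 (2R)-6-methyl-2-[(2R)-oxiran-2-yl]hept-5-en-2-ol
Product: 22 triethyl({(2R)-6-methyl-2-[(2R)-oxiran-2-yl]hept-5-en-2-yl}oxy)silane
Conditions: Et3SiOTf (1.3 equiv), 2,6-lutidine (2 equiv), CH2Cl2, −78 °C
Reagents that add atoms: triethylsilyl trifluoromethanesulfonate, CC[Si](CC)(CC)OS(=O)(=O)C(F)(F)F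
Why: Silyl triflate with a hindered base silylates the tertiary alcohol at −78 °C, which blocks Payne rearrangement and alkoxide side reactions in the coupling.

**Assembly (steps 16–21)**

Step 16
Reactants: 16 trimethyl[(5E)-6-methyl-7-(phenylsulfonyl)hept-5-en-1-yn-1-yl]silane; 22 triethyl({(2R)-6-methyl-2-[(2R)-oxiran-2-yl]hept-5-en-2-yl}oxy)silane
Product: 24 (5E,9R,10R)-6,10,14-trimethyl-7-(phenylsulfonyl)-10-[(triethylsilyl)oxy]-1-(trimethylsilyl)pentadeca-5,13-dien-1-yn-9-ol (both C7 epimers), via lithiated sulfone 23 (not isolated)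
Conditions: 16, n-BuLi (1.1 equiv), THF, −78 °C; then 22, BF3·OEt2 (1.2 equiv), −78 °C; H2O quench
Reagents that add atoms: none
Why: The sulfone-stabilised allylic carbanion opens the BF3-activated terminal epoxide at its CH2 carbon (SN2), forming the C8'–C9' bond without affecting the two carbinol centres; the sulfonyl-bearing carbon forms as an inconsequential epimer mixture.

Step 17
Reactants: 24 (5E,9R,10R)-6,10,14-trimethyl-7-(phenylsulfonyl)-10-[(triethylsilyl)oxy]-1-(trimethylsilyl)pentadeca-5,13-dien-1-yn-9-ol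
Product: 25 (5E,9R,10R)-6,10,14-trimethyl-10-[(triethylsilyl)oxy]-1-(trimethylsilyl)pentadeca-5,13-dien-1-yn-9-ol
Conditions: PdCl2(dppp) (10 mol %; dppp = Ph2P(CH2)3PPh2), LiBHEt3 (3.5 equiv), THF, 0 → 20 °C
Reagents that add atoms: none
Why: Pd-catalysed reductive desulfonylation (Tsuji–Trost-type allylic substitution by hydride through a zerovalent palladium π-allyl intermediate) replaces the sulfonyl group by hydrogen with the E alkene kept.

Step 18
Reactants: 25 (5E,9R,10R)-6,10,14-trimethyl-10-[(triethylsilyl)oxy]-1-(trimethylsilyl)pentadeca-5,13-dien-1-yn-9-ol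
Product: 26 (5E,9R,10R)-6,10,14-trimethylpentadeca-5,13-dien-1-yne-9,10-diol
Conditions: n-Bu4NF (3 equiv), THF, 0 → 20 °C
Reagents that add atoms: none
Why: Fluoride-mediated desilylation cleaves both the O–Si bond of the tertiary silyl ether and the C–Si bond of the alkynylsilane in one operation.

Step 19
Reactants: 26 (5E,9R,10R)-6,10,14-trimethylpentadeca-5,13-dien-1-yne-9,10-diol; 9 1-(chloromethyl)-2-(methoxymethoxy)-3-methylbenzene
Product: 28 (6R,7R,10E,14E)-16-[2-(methoxymethoxy)-3-methylphenyl]-2,6,10,14-tetramethylhexadeca-2,10,14-triene-6,7-diol, via alkenylalane 27 (not isolated)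
Conditions: 26, Me3Al (5 equiv), Cp2ZrCl2 (25 mol %), CH2Cl2, 0 → 23 °C; volatiles removed; then 9 (1.2 equiv), Pd(PPh3)4 (5 mol %), THF, 23 → 45 °C; aq. KNaC4H4O6 work-up
Reagents that add atoms: trimethylaluminium, C[Al](C)C
Why: Negishi zirconium-catalysed carboalumination adds CH3 and Al syn across the terminal alkyne (methyl to the internal carbon), and the alkenylalane couples with the benzylic chloride under zerovalent palladium catalysis with retention, which sets the 2'E alkene and the C1'–C2' bond while the diol is carried as its aluminium diolate.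

Step 20
Reactants: 28 (6R,7R,10E,14E)-16-[2-(methoxymethoxy)-3-methylphenyl]-2,6,10,14-tetramethylhexadeca-2,10,14-triene-6,7-diol
Product: 29 2-[(2E,6E,10R,11R)-10,11-dihydroxy-3,7,11,15-tetramethylhexadeca-2,6,14-trien-1-yl]-6-methylphenol
Conditions: p-TsOH·H2O (0.3 equiv), MeOH, 35 °C, monitored; NaHCO3 quench
Reagents that add atoms: none
Why: Acid-catalysed transacetalisation (MOM methanolysis) frees the phenol under conditions mild enough for the trisubstituted alkenes and the diol.

Step 21
Reactants: 29 2-[(2E,6E,10R,11R)-10,11-dihydroxy-3,7,11,15-tetramethylhexadeca-2,6,14-trien-1-yl]-6-methylphenol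
Product: 30 2-[(2E,6E,10R,11R)-10,11-dihydroxy-3,7,11,15-tetramethylhexadeca-2,6,14-trien-1-yl]-6-methylcyclohexa-2,5-diene-1,4-dione (CNP0229670.3)
Conditions: K2[ON(SO3)2] (potassium nitrosodisulfonate, 2.5 equiv), KH2PO4 buffer, acetone/H2O, 0 → 20 °C
Reagents that add atoms: potassium nitrosodisulfonate, [K+].[K+].[O-]S(=O)(=O)N([O])S(=O)(=O)[O-]
Why: Teuber oxidation: the nitrosodisulfonate radical oxidises the 2,6-disubstituted phenol at its free para position to the 1,4-benzoquinone and does not touch the alkenes or the diol.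

**Compound list**

1 | ethyl 3-oxopentanoate | CCC(=O)CC(=O)OCC | starting material
2 | acrolein | C=CC=O | starting material
3 | ethyl 3-oxo-2-(3-oxopropyl)pentanoate (racemic) | CCC(=O)C(CCC=O)C(=O)OCC | intermediate
4 | ethyl 4-hydroxy-3-methyl-2-oxocyclohexane-1-carboxylate (aldol adduct, diastereomer mixture) | CCOC(=O)C1CCC(O)C(C)C1=O | intermediate
5 | ethyl 3-methyl-2-oxocyclohex-3-ene-1-carboxylate (racemic) | CCOC(=O)C1CCC=C(C)C1=O | intermediate
6 | ethyl 2-hydroxy-3-methylbenzoate | CCOC(=O)c1cccc(C)c1O | intermediate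
7 | ethyl 2-(methoxymethoxy)-3-methylbenzoate | CCOC(=O)c1cccc(C)c1OCOC | intermediate
8 | [2-(methoxymethoxy)-3-methylphenyl]methanol | OCc1cccc(C)c1OCOC | intermediate
9 | 1-(chloromethyl)-2-(methoxymethoxy)-3-methylbenzene | ClCc1cccc(C)c1OCOC | intermediate
10 | trimethyl(prop-1-yn-1-yl)silane | CC#C[Si](C)(C)C | starting material
11 | 1-bromo-3-methylbut-2-ene | CC(C)=CCBr | starting material
12 | [3-(trimethylsilyl)prop-2-yn-1-yl]lithium | [Li]CC#C[Si](C)(C)C | intermediate
13 | trimethyl(6-methylhept-5-en-1-yn-1-yl)silane | CC(C)=CCCC#C[Si](C)(C)C | intermediate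
14 | (2E)-2-methyl-7-(trimethylsilyl)hept-2-en-6-yn-1-ol | OC/C(C)=C/CCC#C[Si](C)(C)C | intermediate
15 | [(5E)-7-bromo-6-methylhept-5-en-1-yn-1-yl]trimethylsilane | BrC/C(C)=C/CCC#C[Si](C)(C)C | intermediate
16 | trimethyl[(5E)-6-methyl-7-(phenylsulfonyl)hept-5-en-1-yn-1-yl]silane | O=S(=O)(C/C(C)=C/CCC#C[Si](C)(C)C)c1ccccc1 | intermediate
17 | nerol, (2Z)-3,7-dimethylocta-2,6-dien-1-ol | CC(C)=CCC/C(C)=C\CO | starting material
18 | [(2R,3S)-3-methyl-3-(4-methylpent-3-en-1-yl)oxiran-2-yl]methanol | CC(C)=CCC[C@]1(C)O[C@@H]1CO | intermediate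
19 | [(2R,3S)-3-methyl-3-(4-methylpent-3-en-1-yl)oxiran-2-yl]methyl 4-methylbenzenesulfonate | CC(C)=CCC[C@]1(C)O[C@@H]1COS(=O)(=O)c1ccc(C)cc1 | intermediate
20 | (2R,3R)-2,3-dihydroxy-3,7-dimethyloct-6-en-1-yl 4-methylbenzenesulfonate | CC(C)=CCC[C@@](C)(O)[C@H](O)COS(=O)(=O)c1ccc(C)cc1 | intermediate
21 | (2R)-6-methyl-2-[(2R)-oxiran-2-yl]hept-5-en-2-ol | CC(C)=CCC[C@@](C)(O)[C@H]1CO1 | intermediate
22 | triethyl({(2R)-6-methyl-2-[(2R)-oxiran-2-yl]hept-5-en-2-yl}oxy)silane | CC(C)=CCC[C@@](C)(O[Si](CC)(CC)CC)[C@H]1CO1 | intermediate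
23 | [(2E)-2-methyl-1-(phenylsulfonyl)-7-(trimethylsilyl)hept-2-en-6-yn-1-yl]lithium | [Li]C(/C(C)=C/CCC#C[Si](C)(C)C)S(=O)(=O)c1ccccc1 | intermediate
24 | (5E,9R,10R)-6,10,14-trimethyl-7-(phenylsulfonyl)-10-[(triethylsilyl)oxy]-1-(trimethylsilyl)pentadeca-5,13-dien-1-yn-9-ol (C7 epimers) | CC(C)=CCC[C@@](C)(O[Si](CC)(CC)CC)[C@H](O)CC(/C(C)=C/CCC#C[Si](C)(C)C)S(=O)(=O)c1ccccc1 | intermediate
25 | (5E,9R,10R)-6,10,14-trimethyl-10-[(triethylsilyl)oxy]-1-(trimethylsilyl)pentadeca-5,13-dien-1-yn-9-ol | CC(C)=CCC[C@@](C)(O[Si](CC)(CC)CC)[C@H](O)CC/C(C)=C/CCC#C[Si](C)(C)C | intermediate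
26 | (5E,9R,10R)-6,10,14-trimethylpentadeca-5,13-dien-1-yne-9,10-diol | CC(C)=CCC[C@@](C)(O)[C@H](O)CC/C(C)=C/CCC#C | intermediate
27 | dimethyl{(1E,5E)-2,6-dimethyl-8-[(4R,5R)-2,4-dimethyl-4-(4-methylpent-3-en-1-yl)-1,3,2-dioxaluminolan-5-yl]octa-1,5-dien-1-yl}alumane | CC(C)=CCC[C@@]1(C)O[Al](C)O[C@@H]1CC/C(C)=C/CC/C(C)=C/[Al](C)C | intermediate
28 | (6R,7R,10E,14E)-16-[2-(methoxymethoxy)-3-methylphenyl]-2,6,10,14-tetramethylhexadeca-2,10,14-triene-6,7-diol | CC(C)=CCC[C@@](C)(O)[C@H](O)CC/C(C)=C/CC/C(C)=C/Cc1cccc(C)c1OCOC | intermediate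
29 | 2-[(2E,6E,10R,11R)-10,11-dihydroxy-3,7,11,15-tetramethylhexadeca-2,6,14-trien-1-yl]-6-methylphenol | CC(C)=CCC[C@@](C)(O)[C@H](O)CC/C(C)=C/CC/C(C)=C/Cc1cccc(C)c1O | intermediate
30 | 2-[(2E,6E,10R,11R)-10,11-dihydroxy-3,7,11,15-tetramethylhexadeca-2,6,14-trien-1-yl]-6-methylcyclohexa-2,5-diene-1,4-dione | CC(C)=CCC[C@@](C)(O)[C@H](O)CC/C(C)=C/CC/C(C)=C/CC1=CC(=O)C=C(C)C1=O | target

**Step count**

Total step count: 21 (fragment A steps 1–6, fragment B steps 7–10, fragment C steps 11–15, assembly steps 16–21).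
Longest linear sequence: 11 steps (steps 11–21, from nerol).

**The three steps most likely to fail**

Step 2. The δ-keto aldehyde can divert to a dihydropyranol or 4H-pyran through its enol oxygen, or oligomerise, instead of closing the carbocycle. The fallback sets out from 1 and comes back at 6. Compound 1 is O-silylated (Me3SiCl, Et3N) to ethyl 3-[(trimethylsilyl)oxy]pent-2-enoate F1, which LiN(iPr)2 and Me3SiCl convert into 1-ethoxy-1,3-bis[(trimethylsilyl)oxy]penta-1,3-diene F2. TiCl4-mediated reaction of F2 with 1,1,3,3-tetramethoxypropane (CH2Cl2, −78 → 20 °C) joins the diene terminus to one acetal carbon and then closes the ring by an intramolecular Mukaiyama aldol condensation with loss of methanol. This gives salicylate 6 directly and replaces steps 1–3.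

Step 17 (together with step 16 before it). Hydride can attack the allyl–palladium intermediate at C6' as well as C8', which would move or isomerise the 6' alkene, and the sulfone alkylation next to the fully substituted C11' may be slow. The fallback sets out from 22 and comes back at 25. Epoxide 22 is opened with propargyllithium 12 and BF3·OEt2 to give (5R,6R)-6,10-dimethyl-6-[(triethylsilyl)oxy]-1-(trimethylsilyl)undec-9-en-1-yn-5-ol F3. Brief K2CO3/MeOH treatment removes the C-silyl group and gives (5R,6R)-6,10-dimethyl-6-[(triethylsilyl)oxy]undec-9-en-1-yn-5-ol F4. Carboalumination (Me3Al, Cp2ZrCl2) followed by I2 gives (1E,5R,6R)-1-iodo-2,6,10-trimethyl-6-[(triethylsilyl)oxy]undeca-1,9-dien-5-ol F5, so the 6'E alkene is set by carbometalation and not by allyl chemistry. Negishi coupling (Pd(PPh3)4, THF) of F5 with bromo[4-(trimethylsilyl)but-3-yn-1-yl]zinc F6, made from (4-bromobut-1-yn-1-yl)trimethylsilane and Zn/LiCl, gives 25.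

Step 19. The one-pot sequence asks the alkenylalane to transmetalate to palladium in the presence of an aluminium diolate and residual methylaluminium species, and methyl transfer or benzyl homocoupling can compete. The fallback sets out from 26 (and 9) and comes back at 28. The carbometalation is quenched with I2 to give the isolable (1E,5E,9R,10R)-1-iodo-2,6,10,14-tetramethylpentadeca-1,5,13-triene-9,10-diol F7. The polarity of the coupling is then reversed: 9 is converted with Zn dust and LiCl in THF into chloro{[2-(methoxymethoxy)-3-methylphenyl]methyl}zinc F8, and Negishi coupling of F7 with excess F8 (Pd(PPh3)4, THF, 20 → 50 °C) gives 28 with retention of the 2'E geometry.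

**Further compounds**

F1 | step 2 | ethyl 3-[(trimethylsilyl)oxy]pent-2-enoate (geometric isomers) | CCOC(=O)C=C(CC)O[Si](C)(C)C
F2 | step 2 | 1-ethoxy-1,3-bis[(trimethylsilyl)oxy]penta-1,3-diene (geometric isomers) | CCOC(O[Si](C)(C)C)=CC(O[Si](C)(C)C)=CC
F3 | step 17 | (5R,6R)-6,10-dimethyl-6-[(triethylsilyl)oxy]-1-(trimethylsilyl)undec-9-en-1-yn-5-ol | CC(C)=CCC[C@@](C)(O[Si](CC)(CC)CC)[C@H](O)CCC#C[Si](C)(C)C
F4 | step 17 | (5R,6R)-6,10-dimethyl-6-[(triethylsilyl)oxy]undec-9-en-1-yn-5-ol | CC(C)=CCC[C@@](C)(O[Si](CC)(CC)CC)[C@H](O)CCC#C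
F5 | step 17 | (1E,5R,6R)-1-iodo-2,6,10-trimethyl-6-[(triethylsilyl)oxy]undeca-1,9-dien-5-ol | CC(C)=CCC[C@@](C)(O[Si](CC)(CC)CC)[C@H](O)CC/C(C)=C/I
F6 | step 17 | bromo[4-(trimethylsilyl)but-3-yn-1-yl]zinc | Br[Zn]CCC#C[Si](C)(C)C
F7 | step 19 | (1E,5E,9R,10R)-1-iodo-2,6,10,14-tetramethylpentadeca-1,5,13-triene-9,10-diol | CC(C)=CCC[C@@](C)(O)[C@H](O)CC/C(C)=C/CC/C(C)=C/I
F8 | step 19 | chloro{[2-(methoxymethoxy)-3-methylphenyl]methyl}zinc | Cl[Zn]Cc1cccc(C)c1OCOC
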